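The route rests on cutting the C1–C10 bond of the seven-membered ring. Ring carbons C5–C6, C7 and C8=C9 form the retron of a cyclohepta-1,4-diene, so the ring is traced back to a cis-1-alkenyl-2-vinylcyclopropane (C6, C7, C8) and a Cope rearrangement. In one operation this [3,3] shift opens the cyclopropane, closes the seven-membered ring onto the five-membered ring, creates the quaternary C1 with C10 cis to the isopropyl group, and leaves C8=C9 in place and C5=C6 as a handle for C5–H and C6–O. The precursor is a cyclopentene from (S)-terpinen-4-ol (C1–C6) carrying a cis-2-methyl-2-vinylcyclopropyl group whose configuration is set by a reagent-controlled cyclopropanation.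

Key step: step 9

Numbering: daucane numbers are used for all intermediates. C1 is the methyl-bearing quaternary fusion carbon, C2 and C3 the five-ring CH2 groups, C4 the isopropyl carbinol, C5 the fusion CH, C6 the ester carbinol, C7 CH2, C8 the methyl-bearing alkene carbon, C9 the alkene CH and C10 CH2.

Assumption: (S)-(+)-terpinen-4-ol is bought in high enantiomeric purity; any (R)-enantiomer would become a diastereomer at the reagent-controlled cyclopropanation (step 6) and be removed there by chromatography.

Step 1
Reactants: 1 (S)-(+)-terpinen-4-ol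
Product: 2 (S)-terpinen-4-ol triethylsilyl ether (triethyl{[(1S)-4-methyl-1-(propan-2-yl)cyclohex-3-en-1-yl]oxy}silane)
Conditions: Et3SiOTf, 2,6-lutidine, CH2Cl2, 0 °C to rt
Reagents that add atoms: triethylsilyl trifluoromethanesulfonate, CC[Si](CC)(CC)OS(=O)(=O)C(F)(F)F
Why: Silylation of an alcohol with a silyl triflate and a hindered pyridine base caps even a tertiary hydroxyl, the ether keeps the later β-oxygenated keto aldehyde from hemiketal formation, retro-aldol cleavage and dehydration, and the stereocentre is not touched.

Step 2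
Reactants: 2 (S)-terpinen-4-ol triethylsilyl ether
Product: 4 (3S)-6-oxo-3-(propan-2-yl)-3-(triethylsilyloxy)heptanal, via secondary ozonide 3 (not isolated)
Conditions: O3, CH2Cl2, −78 °C; then Me2S, −78 °C to rt
Reagents that add atoms: ozone, [O-][O+]=O
Why: Ozonolysis with reductive work-up cleaves the only C=C bond into the methyl ketone (C1) and the aldehyde (C6), while the silyl ether and the hydrogen-free stereocentre are inert to ozone and dimethyl sulfide.

Step 3
Reactants: 4 (3S)-6-oxo-3-(propan-2-yl)-3-(triethylsilyloxy)heptanal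
Product: 5 (5R)-2-methyl-5-(propan-2-yl)-5-(triethylsilyloxy)cyclopent-1-ene-1-carbaldehyde
Conditions: piperidine, AcOH (0.3 equiv each), PhMe, 60 °C
Reagents that add atoms: none
Why: In this intramolecular aldol condensation under secondary-amine salt catalysis the aldehyde forms its enamine far faster than the ketone, the α-carbon (C5) closes onto the methyl ketone (C1) to the five-membered ring and loss of water gives the conjugated enal, as is known for 3-substituted 6-oxoheptanals, and C4 has no hydrogen to lose.

Step 4
Reactants: 5 (5R)-2-methyl-5-(propan-2-yl)-5-(triethylsilyloxy)cyclopent-1-ene-1-carbaldehyde; 6 ethyl 2-[bis(2,2,2-trifluoroethoxy)phosphoryl]propanoate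
Product: 7 ethyl (2Z)-2-methyl-3-[(5R)-2-methyl-5-(propan-2-yl)-5-(triethylsilyloxy)cyclopent-1-en-1-yl]prop-2-enoate
Conditions: KN(SiMe3)2, 18-crown-6, THF, −78 °C
Reagents that add atoms: none
Why: In the Still–Gennari olefination the electron-poor trifluoroethyl phosphonate with a dissociated potassium counter-ion eliminates faster than its adducts equilibrate, which should place the ester and the cyclopentenyl group cis on the new C6=C8 bond (Z), the geometry needed for a cis cyclopropane.

Step 5
Reactants: 7 ethyl (2Z)-2-methyl-3-[(5R)-2-methyl-5-(propan-2-yl)-5-(triethylsilyloxy)cyclopent-1-en-1-yl]prop-2-enoate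
Product: 8 (2Z)-2-methyl-3-[(5R)-2-methyl-5-(propan-2-yl)-5-(triethylsilyloxy)cyclopent-1-en-1-yl]prop-2-en-1-ol
Conditions: i-Bu2AlH, CH2Cl2, −78 °C; aq. potassium sodium tartrate
Reagents that add atoms: none
Why: Aluminium hydride 1,2-reduction of the conjugated ester gives the allylic alcohol without touching the alkene geometry or the silyl ether.

Step 6
Reactants: 8 (2Z)-2-methyl-3-[(5R)-2-methyl-5-(propan-2-yl)-5-(triethylsilyloxy)cyclopent-1-en-1-yl]prop-2-en-1-ol; 9 diiodomethane
Product: 10 [(1S,2R)-1-methyl-2-{(5R)-2-methyl-5-(propan-2-yl)-5-(triethylsilyloxy)cyclopent-1-en-1-yl}cyclopropyl]methanol (CH2OH and cyclopentenyl cis)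
Conditions: Zn(CH2I)2·DME (from Et2Zn and 9), (4R,5R)-2-butyl-N,N,N′,N′-tetramethyl-1,3,2-dioxaborolane-4,5-dicarboxamide, CH2Cl2, −10 °C to rt
Reagents that add atoms: none
Why: In this hydroxyl-directed Simmons–Smith cyclopropanation in its asymmetric dioxaborolane (Charette) form the zinc alkoxide bound to the chiral boronate delivers CH2 (C7) only to the neighbouring C6=C8 bond, stereospecifically so that the Z geometry becomes the cis relation, and by the usual facial model the (4R,5R) reagent should select the face that gives the (1S,2R) cyclopropane.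

Step 7
Reactants: 10 [(1S,2R)-1-methyl-2-{(5R)-2-methyl-5-(propan-2-yl)-5-(triethylsilyloxy)cyclopent-1-en-1-yl}cyclopropyl]methanol
Product: 11 (1S,2S)-1-methyl-2-[(5R)-2-methyl-5-(propan-2-yl)-5-(triethylsilyloxy)cyclopent-1-en-1-yl]cyclopropane-1-carbaldehyde
Conditions: Dess–Martin periodinane, NaHCO3, CH2Cl2, 0 °C to rt; filtered and used at once
Reagents that add atoms: none
Why: Dess–Martin oxidation under buffered neutral conditions converts the neopentyl-type primary alcohol into the aldehyde, which has no α-hydrogen to epimerise and is used directly because cis-2-alkenylcyclopropanecarbaldehydes can equilibrate with dihydrooxepines on standing.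

Step 8
Reactants: 11 (1S,2S)-1-methyl-2-[(5R)-2-methyl-5-(propan-2-yl)-5-(triethylsilyloxy)cyclopent-1-en-1-yl]cyclopropane-1-carbaldehyde; 12 methyltriphenylphosphonium bromide
Product: 13 triethyl{[(1R)-2-[(1R,2R)-2-ethenyl-2-methylcyclopropyl]-3-methyl-1-(propan-2-yl)cyclopent-2-en-1-yl]oxy}silane (vinyl and cyclopentenyl cis)
Conditions: 12, KOt-Bu, THF, 0 °C; then 11, 0 °C to rt
Reagents that add atoms: none
Why: Wittig methylenation of the non-enolisable aldehyde adds C10 without touching the cyclopropane stereocentres, and the triene should be isolable at room temperature because its fully substituted terminus raises the barrier of the rearrangement.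

Step 9
Reactants: 13 triethyl{[(1R)-2-[(1R,2R)-2-ethenyl-2-methylcyclopropyl]-3-methyl-1-(propan-2-yl)cyclopent-2-en-1-yl]oxy}silane
Product: 14 (1R,4R)-4-(triethylsilyloxy)dauca-5,8-diene (triethyl{[(3R,8aR)-6,8a-dimethyl-3-(propan-2-yl)-1,2,3,5,8,8a-hexahydroazulen-3-yl]oxy}silane)
Conditions: degassed PhMe, 110–130 °C, sealed base-washed tube
Reagents that add atoms: none
Why: A concerted [3,3] sigmatropic shift (Cope rearrangement) of the cis-1-alkenyl-2-vinylcyclopropane runs through the boat transition state in which both alkenyl groups are folded over the three-membered ring, so that C10 bonds to C1 while the cyclopropane bond C6–C8 breaks and the alkenes move to C5=C6 and C8=C9. The closest known reaction type is the divinylcyclopropane–cycloheptadiene rearrangement of cis-2-cycloalkenyl-1-vinylcyclopropanes set up by methylenation of the aldehyde, including substrates whose fully substituted terminus becomes a quaternary carbon on heating. The seven-membered ring (C1, C5, C6, C7, C8, C9, C10) closes by pericyclic enlargement of the three-membered ring, annulated onto the existing five-membered ring and not by an exo or endo attack, and the release of cyclopropane strain pays for the quaternary centre. The only new stereocentre, C1, is controlled by the configuration of C6 and C8 together with the obligatory boat geometry: C10 can reach C1 only on the cyclopentene face turned toward C8, which in this diastereomer is the face carrying the isopropyl group, whatever the steric bias of C4. The step needs clean transfer of configuration without cis–trans leakage or a homodienyl 1,5-hydrogen shift; this is secured by the cis arrangement built in steps 4 to 6, by C6 carrying only hydrogen next to the crowded C4, by the C8 methyl being trans to the cyclopentenyl group, and by the absence of a donor–acceptor pair on the cyclopropane, which should keep it configurationally stable at this temperature.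

Step 10
Reactants: 14 (1R,4R)-4-(triethylsilyloxy)dauca-5,8-diene
Product: 15 (1R,4R)-dauca-5,8-dien-4-ol
Conditions: Bu4NF, THF, rt to 50 °C
Reagents that add atoms: none
Why: Fluoride-induced desilylation frees the tertiary allylic C4 hydroxyl under basic conditions that cannot ionise it, and nothing else in the molecule responds to fluoride.

Step 11
Reactants: 15 (1R,4R)-dauca-5,8-dien-4-ol
Product: 16 (1R,4R,5S,6R)-5,6-epoxydauc-8-en-4-ol (epoxide oxygen on the face of the C4 hydroxyl)
Conditions: VO(acac)2 (cat.), t-BuOOH, CH2Cl2, 0 °C to rt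
Reagents that add atoms: tert-butyl hydroperoxide, CC(C)(C)OO
Why: In the vanadium-catalysed hydroxyl-directed epoxidation the vanadate ester of the C4 alkoxide passes the peroxide oxygen to the adjacent C5=C6 bond on the face of the hydroxyl, which sets C5 and C6 and leaves the remote, undirected C8=C9 bond alone.

Step 12
Reactants: 16 (1R,4R,5S,6R)-5,6-epoxydauc-8-en-4-ol
Product: 17 6-epi-jaeschkeanadiol ((1R,4R,5S,6R)-dauc-8-ene-4,6-diol)
Conditions: Cp2TiCl2, Mn dust, THF, rt (gives Cp2TiCl); then 16, 1,4-cyclohexadiene (excess), THF, rt; aq. NaH2PO4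
Reagents that add atoms: none
Why: In this reductive epoxide opening by titanocene monochloride (trivalent titanium) electron transfer breaks the C5–O bond to the tertiary C5 radical with the titanium alkoxide on C6, and 1,4-cyclohexadiene should transfer hydrogen to the face of C5 away from the titanoxy group, the angular methyl and the C4 oxygen, which gives the trans ring fusion while C6 keeps the epoxide configuration.

Step 13
Reactants: 17 6-epi-jaeschkeanadiol
Product: 18 (1R,4R,5R)-4-hydroxydauc-8-en-6-one (trans-fused; the C5 descriptor changes by priority only)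
Conditions: Dess–Martin periodinane, NaHCO3, CH2Cl2, 0 °C
Reagents that add atoms: none
Why: Dess–Martin oxidation takes the secondary C6 alcohol to the ketone and cannot oxidise the tertiary C4 hydroxyl, and the buffered neutral medium should leave the C5 stereocentre, the β,γ-alkene and the β-hydroxy ketone (retro-aldol) intact.

Step 14
Reactants: 18 (1R,4R,5R)-4-hydroxydauc-8-en-6-one
Product: 19 jaeschkeanadiol ((1R,4R,5S,6S)-dauc-8-ene-4,6-diol)
Conditions: Me4NBH(OAc)3, MeCN/AcOH, −30 to 0 °C
Reagents that add atoms: none
Why: In the Evans–Saksena directed reduction the C4 hydroxyl exchanges onto boron and delivers hydride internally to the carbonyl face on its own side, so the new C6 hydroxyl appears on the opposite face (1,3-anti to the C4 hydroxyl, cis to H5), whereas the free triacetoxyborohydride is too weak to reduce the ketone from outside.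

Step 15
Reactants: 19 jaeschkeanadiol; 20 3,4-dimethoxybenzoyl chloride
Product: 21 jaeschkeanadiol 6-O-(3,4-dimethoxybenzoate) ((3R,3aS,4S,8aR)-3-hydroxy-6,8a-dimethyl-3-(propan-2-yl)-1,2,3,3a,4,5,8,8a-octahydroazulen-4-yl 3,4-dimethoxybenzoate)
Conditions: pyridine, DMAP (cat.), CH2Cl2, rt
Reagents that add atoms: none
Why: DMAP-catalysed acylation esterifies the secondary C6 hydroxyl with retention, while the hindered tertiary C4 hydroxyl does not react.

Compound list
1 | (S)-(+)-terpinen-4-ol | CC1=CC[C@](O)(C(C)C)CC1 | starting material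
2 | (S)-terpinen-4-ol triethylsilyl ether | CC1=CC[C@](O[Si](CC)(CC)CC)(C(C)C)CC1 | intermediate
3 | secondary ozonide of 2 (1,2,4-trioxolane across the former C=C, both bridge orientations) | CC12CC[C@@](O[Si](CC)(CC)CC)(C(C)C)CC(OO1)O2 | intermediate (not isolated)
4 | (3S)-6-oxo-3-(propan-2-yl)-3-(triethylsilyloxy)heptanal | O=CC[C@](O[Si](CC)(CC)CC)(C(C)C)CCC(C)=O | intermediate
5 | (5R)-2-methyl-5-(propan-2-yl)-5-(triethylsilyloxy)cyclopent-1-ene-1-carbaldehyde | O=CC1=C(C)CC[C@@]1(O[Si](CC)(CC)CC)C(C)C | intermediate
6 | ethyl 2-[bis(2,2,2-trifluoroethoxy)phosphoryl]propanoate | CCOC(=O)C(C)P(=O)(OCC(F)(F)F)OCC(F)(F)F | starting material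
7 | ethyl (2Z)-2-methyl-3-[(5R)-2-methyl-5-(propan-2-yl)-5-(triethylsilyloxy)cyclopent-1-en-1-yl]prop-2-enoate | CCOC(=O)/C(C)=C\C1=C(C)CC[C@@]1(O[Si](CC)(CC)CC)C(C)C | intermediate
8 | (2Z)-2-methyl-3-[(5R)-2-methyl-5-(propan-2-yl)-5-(triethylsilyloxy)cyclopent-1-en-1-yl]prop-2-en-1-ol | OC/C(C)=C\C1=C(C)CC[C@@]1(O[Si](CC)(CC)CC)C(C)C | intermediate
9 | diiodomethane | ICI | starting material
10 | [(1S,2R)-1-methyl-2-{(5R)-2-methyl-5-(propan-2-yl)-5-(triethylsilyloxy)cyclopent-1-en-1-yl}cyclopropyl]methanol | OC[C@@]1(C)C[C@H]1C2=C(C)CC[C@@]2(O[Si](CC)(CC)CC)C(C)C | intermediate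
11 | (1S,2S)-1-methyl-2-[(5R)-2-methyl-5-(propan-2-yl)-5-(triethylsilyloxy)cyclopent-1-en-1-yl]cyclopropane-1-carbaldehyde | O=C[C@@]1(C)C[C@H]1C2=C(C)CC[C@@]2(O[Si](CC)(CC)CC)C(C)C | intermediate
12 | methyltriphenylphosphonium bromide | C[P+](c1ccccc1)(c1ccccc1)c1ccccc1.[Br-] | starting material
13 | triethyl{[(1R)-2-[(1R,2R)-2-ethenyl-2-methylcyclopropyl]-3-methyl-1-(propan-2-yl)cyclopent-2-en-1-yl]oxy}silane | C=C[C@@]1(C)C[C@H]1C2=C(C)CC[C@@]2(O[Si](CC)(CC)CC)C(C)C | intermediate
14 | (1R,4R)-4-(triethylsilyloxy)dauca-5,8-diene | CC1=CC[C@@]2(C)CC[C@@](O[Si](CC)(CC)CC)(C(C)C)C2=CC1 | intermediate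
15 | (1R,4R)-dauca-5,8-dien-4-ol | CC1=CC[C@@]2(C)CC[C@@](O)(C(C)C)C2=CC1 | intermediate
16 | (1R,4R,5S,6R)-5,6-epoxydauc-8-en-4-ol | CC1=CC[C@@]2(C)CC[C@@](O)(C(C)C)[C@]23O[C@@H]3C1 | intermediate
17 | 6-epi-jaeschkeanadiol, (1R,4R,5S,6R)-dauc-8-ene-4,6-diol | O[C@@H]1CC(C)=CC[C@@]2(C)CC[C@@](O)(C(C)C)[C@H]12 | intermediate
18 | (1R,4R,5R)-4-hydroxydauc-8-en-6-one | O=C1CC(C)=CC[C@@]2(C)CC[C@@](O)(C(C)C)[C@H]12 | intermediate
19 | jaeschkeanadiol, (1R,4R,5S,6S)-dauc-8-ene-4,6-diol | O[C@H]1CC(C)=CC[C@@]2(C)CC[C@@](O)(C(C)C)[C@H]12 | intermediate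
20 | 3,4-dimethoxybenzoyl chloride | COc1ccc(C(=O)Cl)cc1OC | starting material
21 | jaeschkeanadiol 6-O-(3,4-dimethoxybenzoate) | COc1ccc(C(=O)O[C@H]2CC(C)=CC[C@@]3(C)CC[C@@](O)(C(C)C)[C@H]23)cc1OC | target

Total step count: 15. Longest linear sequence: 15 steps (1 to 21).

Steps most likely to fail

Step 9. The methyl on C1 must sit over the three-membered ring in the boat, so the rearrangement may be slow. At the temperature then required, one-centre epimerisation of the cyclopropane through a diradical could erode the transfer of configuration to C1. The fallback sets out from 5 and returns at 14; it makes the cyclopropane catalytically and with an ester on C8, which weakens the C6–C8 bond that has to break. Wittig methylenation of 5 (ylide from 12, KOt-Bu, THF) gives the vinylcyclopentene F1. Methyl 2-diazobut-3-enoate F2 is made fresh from methyl but-3-enoate by diazo transfer (4-acetamidobenzenesulfonyl azide, DBU, MeCN, 0 °C). It is decomposed in the presence of F1 by dirhodium tetrakis[N-(4-dodecylbenzenesulfonyl)prolinate], Rh2(DOSP)4, in hexane at −78 °C to rt, using the catalyst enantiomer that attacks the required face. The vinylcarbenoid should cyclopropanate the terminal C6=C7 bond to the cis-divinylcyclopropane ester F3. F3 should rearrange in the same flask, or on gentle warming, to the cycloheptadiene ester F4 (tandem cyclopropanation/Cope rearrangement, a formal [4+3] cycloaddition). i-Bu2AlH (CH2Cl2, −78 °C) reduces F4 to the allylic alcohol F5. Mesylation (MsCl, Et3N, CH2Cl2, 0 °C) gives the mesylate F6, and LiEt3BH (THF, 0 °C) turns CH2OMs into the C8 methyl group of 14.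

Step 12. Hydrogen may be transferred to the lower face of the planar C5 radical, which gives the cis fusion. The radical may also take a second electron and lose the titanium-bound oxygen, which regenerates the diene. Metal halides may also trigger a 1,2-shift of the isopropyl group in the epoxy alcohol before electron transfer; for that reason no ionic hydride opening is offered. The fallback sets out from 14 and returns at 19; it replaces the radical by a concerted syn addition that puts H on C5 and OH on C6 on the same face, the natural arrangement, so the oxidation/reduction at C6 is not needed either. The exposed C8=C9 bond of 14 is masked as the 8,9-epoxide F7 (m-CPBA, NaHCO3, CH2Cl2, −20 °C); the C5=C6 bond is shielded by two quaternary neighbours and deactivated by the allylic silyloxy group. Hydroboration–oxidation (BH3·THF, 0 °C to rt; then NaOH, H2O2) from the face away from the angular methyl and the silyloxy group should give the epoxy alcohol F8. Deoxygenation of the epoxide with WCl6/n-BuLi (excess, THF, −78 °C to rt) restores C8=C9 in the 4-O-triethylsilyl ether of jaeschkeanadiol F9. Bu4NF (THF) then gives 19.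

Step 14. The hindered tertiary C4 hydroxyl may exchange onto boron too slowly, so that reduction stalls or proceeds from outside with poor or reversed facial selectivity. The fallback sets out from 17 and arrives directly at 21: Mitsunobu esterification with 3,4-dimethoxybenzoic acid (PPh3, diisopropyl azodicarboxylate, PhMe, 0 °C to rt) inverts C6 and installs the ester in one step, while the tertiary hydroxyl stays free. No new compound arises (F0).

Further compounds
F1 | step 9 | triethyl{[(1R)-2-ethenyl-3-methyl-1-(propan-2-yl)cyclopent-2-en-1-yl]oxy}silane | C=CC1=C(C)CC[C@@]1(O[Si](CC)(CC)CC)C(C)C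
F2 | step 9 | methyl 2-diazobut-3-enoate | C=CC(=[N+]=[N-])C(=O)OC
F3 | step 9 | methyl cis-1-ethenyl-2-[(5R)-2-methyl-5-(propan-2-yl)-5-(triethylsilyloxy)cyclopent-1-en-1-yl]cyclopropane-1-carboxylate (vinyl and cyclopentenyl cis, not isolated) | C=C[C@@]1(C(=O)OC)C[C@H]1C2=C(C)CC[C@@]2(O[Si](CC)(CC)CC)C(C)C
F4 | step 9 | methyl (1R,4R)-4-(triethylsilyloxy)-14-nordauca-5,8-diene-8-carboxylate (14 with CO2Me in place of the C8 methyl) | COC(=O)C1=CC[C@@]2(C)CC[C@@](O[Si](CC)(CC)CC)(C(C)C)C2=CC1
F5 | step 9 | (1R,4R)-4-(triethylsilyloxy)dauca-5,8-dien-14-ol (C8–CH2OH) | OCC1=CC[C@@]2(C)CC[C@@](O[Si](CC)(CC)CC)(C(C)C)C2=CC1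
F6 | step 9 | methanesulfonate of F5 | CS(=O)(=O)OCC1=CC[C@@]2(C)CC[C@@](O[Si](CC)(CC)CC)(C(C)C)C2=CC1
F7 | step 12 | (1R,4R)-8,9-epoxy-4-(triethylsilyloxy)dauc-5-ene (either epoxide face) | CC12OC1C[C@@]3(C)CC[C@@](O[Si](CC)(CC)CC)(C(C)C)C3=CC2
F8 | step 12 | (1R,4R,5S,6S)-8,9-epoxy-4-(triethylsilyloxy)daucan-6-ol | O[C@H]1CC2(C)OC2C[C@@]3(C)CC[C@@](O[Si](CC)(CC)CC)(C(C)C)[C@H]13
F9 | step 12 | jaeschkeanadiol 4-O-triethylsilyl ether | O[C@H]1CC(C)=CC[C@@]2(C)CC[C@@](O[Si](CC)(CC)CC)(C(C)C)[C@H]12
F0 | step 14 | none | none
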